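**Retrosynthetic overview**

1. Target 14 comes from 13 by hydrogenolysis of the 3-O-benzyl group, and 13 from 12 by methylation of O7; both steps change only oxygen substituents.
2. Ring A of 12 is opened at C5–C6. It carries oxygen on C5, C7 and C8a in a 1,3,5 pattern plus a methoxy group on C8, so it is folded from γ-pyranone 11 (ring C, with O1–C8a already in place): the ester on C4a is C5, and the side chain CH(OMe)–CO–CH3 on C8a is C8–C7–C6.
3. 11 comes from 9 by acetylation of the C8 methylene group (lateral anion plus N-methoxy-N-methylacetamide).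
4. Ring C of 9 is made by C4–C4a acylation of methyl 4-methoxyacetoacetate 6 with β-chloroacryloyl chloride 7, then O1–C2 closure by addition–elimination; 7 comes from chloroformylation and oxidation of ketone 3, itself from aryl Grignard reagent 1 and Weinreb amide 2.
5. Ring order: ring B is bought, ring C is closed in step 4, ring A in step 6.

Key step: step 6

Remark: 4, 5, 7 and 8 are carried as mixtures of geometric isomers at the chlorovinyl double bond, which is consumed in the ring closure of step 4. Compound 11 is racemic at C8, and that centre becomes aromatic in step 6. The target has no stereocentre.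

**Route**

Step 1
Reactants: 1 3,4,5-trimethoxyphenylmagnesium bromide (commercial THF solution); 2 2-(benzyloxy)-N-methoxy-N-methylacetamide
Product: 3 2-(benzyloxy)-1-(3,4,5-trimethoxyphenyl)ethan-1-one
Conditions: THF, 0 °C to rt; aq. NH4Cl
Reagents that add atoms: none
Why: Weinreb ketone synthesis, in which the aryl Grignard reagent adds once to the N-methoxy-N-methylamide and the magnesium chelate holds the tetrahedral adduct until work-up, so no tertiary alcohol should form.

Step 2
Reactants: 3 2-(benzyloxy)-1-(3,4,5-trimethoxyphenyl)ethan-1-one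
Product: 4 2-(benzyloxy)-3-chloro-3-(3,4,5-trimethoxyphenyl)prop-2-enal (mixture of geometric isomers)
Conditions: POCl3 (3 equiv), DMF, 0 °C then 60 °C; ice-cold aq. NaOAc
Reagents that add atoms: POCl3, O=P(Cl)(Cl)Cl; N,N-dimethylformamide, CN(C)C=O; water, O
Why: Vilsmeier–Haack–Arnold chloroformylation, in which the only enolisable position (the benzyloxymethylene carbon) is formylated by the chloroiminium salt and the ketone oxygen is exchanged for chloride, as is usual for aryl alkyl ketones; the acyl-deactivated arene and the benzyl ether should tolerate the reagent.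

Step 3
Reactants: 4 2-(benzyloxy)-3-chloro-3-(3,4,5-trimethoxyphenyl)prop-2-enal
Product: 5 2-(benzyloxy)-3-chloro-3-(3,4,5-trimethoxyphenyl)prop-2-enoic acid (mixture of geometric isomers)
Conditions: NaClO2, NaH2PO4, 2-methyl-2-butene, t-BuOH/H2O, rt
Reagents that add atoms: NaClO2, [Na+].[O-]Cl=O
Why: Pinnick oxidation converts the enal into the acid under buffered conditions that should leave the vinyl chloride, the enol ether and the electron-rich arene untouched, the alkene scavenger removing the hypochlorous acid formed.

Step 4
Reactants: 5 2-(benzyloxy)-3-chloro-3-(3,4,5-trimethoxyphenyl)prop-2-enoic acid; 6 methyl 4-methoxy-3-oxobutanoate (methyl 4-methoxyacetoacetate)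
Product: 9 methyl 5-(benzyloxy)-2-(methoxymethyl)-4-oxo-6-(3,4,5-trimethoxyphenyl)-4H-pyran-3-carboxylate, via acid chloride 7 (not isolated), via open-chain tricarbonyl ester 8 (not isolated)
Conditions: (COCl)2, cat. DMF, CH2Cl2, 0 °C to rt, evaporate; then 6 (1.1 equiv), MgCl2 (1.1 equiv), Et3N (3.5 equiv), MeCN, 0 °C to rt, then 70 °C
Reagents that add atoms: none
Why: Acid chloride formation is followed by C-acylation of the magnesium enolate of the β-keto ester (Rathke-type conditions) and then by oxa-Michael addition of the enolised methoxyacetyl oxygen to the β-chlorovinyl ketone with loss of chloride (addition–elimination), the logic by which chromone-3-carboxylates and 4-quinolones are closed from acylated β-keto esters; the chlorovinyl geometry is erased in the addition, and the ketone oxygen should win over the less nucleophilic ester oxygen.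

Step 5
Reactants: 9 methyl 5-(benzyloxy)-2-(methoxymethyl)-4-oxo-6-(3,4,5-trimethoxyphenyl)-4H-pyran-3-carboxylate; 10 N-methoxy-N-methylacetamide
Product: 11 methyl 5-(benzyloxy)-2-(1-methoxy-2-oxopropyl)-4-oxo-6-(3,4,5-trimethoxyphenyl)-4H-pyran-3-carboxylate (racemic, used crude)
Conditions: LiN(SiMe3)2 (2.2 equiv), THF, −78 °C; then 10 (1.5 equiv), −78 to −20 °C; aq. NH4Cl
Reagents that add atoms: none
Why: Lateral (vinylogous) deprotonation of the 2-alkyl group of the γ-pyranone, helped by the neighbouring ester, gives an extended enolate that is acetylated at C8 by the Weinreb amide (crossed Claisen-type acylation); the chelated tetrahedral adduct keeps the ketone masked until the quench, so double acylation and premature ring closure should not occur, and the new C8 centre is formed racemic and is removed in step 6.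

Step 6
Reactants: 11 methyl 5-(benzyloxy)-2-(1-methoxy-2-oxopropyl)-4-oxo-6-(3,4,5-trimethoxyphenyl)-4H-pyran-3-carboxylate
Product: 12 3-(benzyloxy)-5,7-dihydroxy-8-methoxy-2-(3,4,5-trimethoxyphenyl)-4H-chromen-4-one
Conditions: LiN(iPr)2 (3.2 equiv), THF, −78 to 0 °C; 1 M HCl
Reagents that add atoms: none
Why: Intramolecular Claisen (Dieckmann-type) condensation: the first equivalent of amide base removes the doubly vinylogous C8–H, the second deprotonates the acetyl methyl group (C6) to a cross-conjugated dianion whose terminal carbon adds to the C5 ester carbonyl on C4a, and loss of methoxide followed by enolisation of the cyclohexenedione gives the aromatic 5,7-bis-phenoxide. The closest known reactions are the base-induced closure of β-polycarbonyl dianions to resorcinols and of 2-acetonylbenzoates to naphthalene-1,3-diols, the γ-pyranone serving here as a masked 1,3,5-triketone. Ring A closes in a 6-(enolendo)-exo-trig mode, forming C5–C6. No stereocentre is created, and the racemic C8 centre of 11 becomes an aromatic carbon. The step needs C-acylation at C6 in place of O-acylation by the C7 enolate oxygen: the dianion is most reactive at its terminal carbon, an enol lactone formed through oxygen would be reopened by the methoxide set free, and the C-acylated product leaves the equilibrium as the aromatic dianion. The 5,7,8 pattern cannot be scrambled because O1–C8a belongs to ring C before ring A exists, and LiN(iPr)2 is chosen because a silylamide would hardly reach the second deprotonation.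

Step 7
Reactants: 12 3-(benzyloxy)-5,7-dihydroxy-8-methoxy-2-(3,4,5-trimethoxyphenyl)-4H-chromen-4-one
Product: 13 3-(benzyloxy)-5-hydroxy-7,8-dimethoxy-2-(3,4,5-trimethoxyphenyl)-4H-chromen-4-one
Conditions: MeI (1.05 equiv), K2CO3 (1.1 equiv), acetone, rt
Reagents that add atoms: iodomethane, CI
Why: Williamson ether synthesis under weak-base control, in which the 7-hydroxyl is the most acidic phenol (conjugated with the C4 carbonyl) while the 5-hydroxyl is held in a hydrogen bond to that carbonyl, so one equivalent of MeI should methylate O7 only.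

Step 8
Reactants: 13 3-(benzyloxy)-5-hydroxy-7,8-dimethoxy-2-(3,4,5-trimethoxyphenyl)-4H-chromen-4-one
Product: 14 3,5-dihydroxy-7,8-dimethoxy-2-(3,4,5-trimethoxyphenyl)-4H-chromen-4-one (3,5-dihydroxy-7,8,3',4',5'-pentamethoxyflavone)
Conditions: H2 (1 atm), 10% Pd/C, EtOAc/MeOH, rt
Reagents that add atoms: none
Why: Catalytic hydrogenolysis cleaves the benzyl enol ether, while the aryl methyl ethers, the chelated phenol and the flavonol double bond should be unaffected under one atmosphere of hydrogen at room temperature.

**Compound list**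

1 | 3,4,5-trimethoxyphenylmagnesium bromide | COc1cc([Mg]Br)cc(OC)c1OC | starting material
2 | 2-(benzyloxy)-N-methoxy-N-methylacetamide | CON(C)C(=O)COCc1ccccc1 | starting material
3 | 2-(benzyloxy)-1-(3,4,5-trimethoxyphenyl)ethan-1-one | COc1cc(C(=O)COCc2ccccc2)cc(OC)c1OC | intermediate
4 | 2-(benzyloxy)-3-chloro-3-(3,4,5-trimethoxyphenyl)prop-2-enal (E/Z mixture) | COc1cc(C(Cl)=C(OCc2ccccc2)C=O)cc(OC)c1OC | intermediate
5 | 2-(benzyloxy)-3-chloro-3-(3,4,5-trimethoxyphenyl)prop-2-enoic acid (E/Z mixture) | COc1cc(C(Cl)=C(OCc2ccccc2)C(=O)O)cc(OC)c1OC | intermediate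
6 | methyl 4-methoxy-3-oxobutanoate | COCC(=O)CC(=O)OC | starting material
7 | 2-(benzyloxy)-3-chloro-3-(3,4,5-trimethoxyphenyl)prop-2-enoyl chloride (E/Z mixture, not isolated) | COc1cc(C(Cl)=C(OCc2ccccc2)C(Cl)=O)cc(OC)c1OC | intermediate
8 | methyl 4-(benzyloxy)-5-chloro-2-(2-methoxyacetyl)-3-oxo-5-(3,4,5-trimethoxyphenyl)pent-4-enoate (E/Z mixture, not isolated) | COCC(=O)C(C(=O)OC)C(=O)C(OCc1ccccc1)=C(Cl)c1cc(OC)c(OC)c(OC)c1 | intermediate
9 | methyl 5-(benzyloxy)-2-(methoxymethyl)-4-oxo-6-(3,4,5-trimethoxyphenyl)-4H-pyran-3-carboxylate | COCc1oc(-c2cc(OC)c(OC)c(OC)c2)c(OCc2ccccc2)c(=O)c1C(=O)OC | intermediate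
10 | N-methoxy-N-methylacetamide | CC(=O)N(C)OC | starting material
11 | methyl 5-(benzyloxy)-2-(1-methoxy-2-oxopropyl)-4-oxo-6-(3,4,5-trimethoxyphenyl)-4H-pyran-3-carboxylate (racemic) | COC(=O)c1c(C(OC)C(C)=O)oc(-c2cc(OC)c(OC)c(OC)c2)c(OCc2ccccc2)c1=O | intermediate
12 | 3-(benzyloxy)-5,7-dihydroxy-8-methoxy-2-(3,4,5-trimethoxyphenyl)-4H-chromen-4-one | COc1c(O)cc(O)c2c(=O)c(OCc3ccccc3)c(-c3cc(OC)c(OC)c(OC)c3)oc12 | intermediate
13 | 3-(benzyloxy)-5-hydroxy-7,8-dimethoxy-2-(3,4,5-trimethoxyphenyl)-4H-chromen-4-one | COc1c(OC)cc(O)c2c(=O)c(OCc3ccccc3)c(-c3cc(OC)c(OC)c(OC)c3)oc12 | intermediate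
14 | 3,5-dihydroxy-7,8-dimethoxy-2-(3,4,5-trimethoxyphenyl)-4H-chromen-4-one | COc1cc(-c2oc3c(OC)c(OC)cc(O)c3c(=O)c2O)cc(OC)c1OC | target

**Step count**

Total step count: 8. Longest linear sequence: 8 steps (1 or 2 to 14).

**Steps most likely to fail**

Step 6 (ring A closure). The terminal enolate may form only in low concentration beside the stabilised C8 anion, and it must attack an ester carbonyl that shares the negative charge of that anion. The acetyl group must also sit on the C4a side of the C8–C8a bond. If closure is slow, the acetyl group may be lost by retro-Claisen attack of the liberated methoxide, or the dianion may decompose. The fallback makes the C5 acyl group more electrophilic and gives it a leaving group that does not attack back. It sets out from 9 and comes back at 12. Me3SnOH in 1,2-dichloroethane at 80 °C should cleave the methyl ester to 5-(benzyloxy)-2-(methoxymethyl)-4-oxo-6-(3,4,5-trimethoxyphenyl)-4H-pyran-3-carboxylic acid F1. Steglich-type coupling with ethanethiol (1-ethyl-3-(3-dimethylaminopropyl)carbodiimide hydrochloride, DMAP, CH2Cl2) should give S-ethyl 5-(benzyloxy)-2-(methoxymethyl)-4-oxo-6-(3,4,5-trimethoxyphenyl)-4H-pyran-3-carbothioate F2. Lateral acetylation as in step 5 should give S-ethyl 5-(benzyloxy)-2-(1-methoxy-2-oxopropyl)-4-oxo-6-(3,4,5-trimethoxyphenyl)-4H-pyran-3-carbothioate F3. Treatment of F3 with LiN(iPr)2 in THF should then close ring A by a thioester Claisen condensation with loss of ethanethiolate, giving 12.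

Step 5 (lateral acetylation). The stabilised extended enolate may add too slowly to the Weinreb amide and be returned as 9 on work-up, or it may attack the ester of a second molecule. The fallback replaces the anionic acylation by a Lewis-acid route. It sets out from 9 and comes back at 11. TBSOTf and Et3N in CH2Cl2 at 0 °C should silylate the C4 carbonyl to a 4-silyloxypyrylium ion, whose C8–H is removed by the amine to give methyl 5-(benzyloxy)-4-[(tert-butyldimethylsilyl)oxy]-2-(methoxymethylidene)-6-(3,4,5-trimethoxyphenyl)-2H-pyran-3-carboxylate F4. Vinylogous Mukaiyama-type acylation of this silyl dienol ether with acetyl chloride and ZnCl2 in CH2Cl2 at −78 to 0 °C should take place at C8, since only that position restores the pyranone, and give 11.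

Step 4 (acylation and pyranone closure). The magnesium enolate may be acylated partly on oxygen, or the oxa-Michael addition and chloride loss may stall under the mild amine conditions and leave mixtures of open-chain enol tautomers. The fallback secures C-acylation through an enamine and separates the ring closure. It sets out from 6 (with 7 made from 5 as before) and comes back at 9. Condensation of 6 with pyrrolidine in toluene with removal of water should give methyl 4-methoxy-3-(pyrrolidin-1-yl)but-2-enoate F5. Acylation of this β-enamino ester at carbon with 7 and Et3N in CH2Cl2 should give methyl 4-(benzyloxy)-5-chloro-2-[2-methoxy-1-(pyrrolidin-1-yl)ethylidene]-3-oxo-5-(3,4,5-trimethoxyphenyl)pent-4-enoate F6. Hydrolysis of the enaminone with 1 M HCl in THF should release 8, and K2CO3 in DMF at 60 °C should close it to 9.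

**Further compounds**

F1 | step 6 | 5-(benzyloxy)-2-(methoxymethyl)-4-oxo-6-(3,4,5-trimethoxyphenyl)-4H-pyran-3-carboxylic acid | COCc1oc(-c2cc(OC)c(OC)c(OC)c2)c(OCc2ccccc2)c(=O)c1C(=O)O
F2 | step 6 | S-ethyl 5-(benzyloxy)-2-(methoxymethyl)-4-oxo-6-(3,4,5-trimethoxyphenyl)-4H-pyran-3-carbothioate | CCSC(=O)c1c(COC)oc(-c2cc(OC)c(OC)c(OC)c2)c(OCc2ccccc2)c1=O
F3 | step 6 | S-ethyl 5-(benzyloxy)-2-(1-methoxy-2-oxopropyl)-4-oxo-6-(3,4,5-trimethoxyphenyl)-4H-pyran-3-carbothioate (racemic) | CCSC(=O)c1c(C(OC)C(C)=O)oc(-c2cc(OC)c(OC)c(OC)c2)c(OCc2ccccc2)c1=O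
F4 | step 5 | methyl 5-(benzyloxy)-4-[(tert-butyldimethylsilyl)oxy]-2-(methoxymethylidene)-6-(3,4,5-trimethoxyphenyl)-2H-pyran-3-carboxylate (E/Z mixture) | COC=C1OC(-c2cc(OC)c(OC)c(OC)c2)=C(OCc2ccccc2)C(O[Si](C)(C)C(C)(C)C)=C1C(=O)OC
F5 | step 4 | methyl 4-methoxy-3-(pyrrolidin-1-yl)but-2-enoate (E/Z mixture) | COCC(=CC(=O)OC)N1CCCC1
F6 | step 4 | methyl 4-(benzyloxy)-5-chloro-2-[2-methoxy-1-(pyrrolidin-1-yl)ethylidene]-3-oxo-5-(3,4,5-trimethoxyphenyl)pent-4-enoate (E/Z mixture) | COCC(N1CCCC1)=C(C(=O)OC)C(=O)C(OCc1ccccc1)=C(Cl)c1cc(OC)c(OC)c(OC)c1
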